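## Retrosynthetic overview

1. Feature: the cyclobutane C4–C5–C11–C10 carries its four carbon substituents all-trans with C10 quaternary; the six-membered enone ring (C1–C2–C3 over C4/C11) and the seven-membered ring (C6–C9 under C5/C10) bridge opposite faces of it.
2. Key disconnection: C3–C4 and C9–C10 are added trans across a C4=C10 cyclobutene ester (vinyl cuprate, then acrolein aldol); the cyclobutene comes from an enantioselective [2+2] of an aldehyde enol silane with a propiolamide.
3. Ring order: four-membered ring ([2+2]), then seven-membered ring (RCM, C7=C8), then six-membered enone ring (C1 added at C11 by homologation, C1–C2 closed by allylsilane–aldehyde addition).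
4. The vinyl nucleophile carries CH2SiMe3 so that the C1–C2 closure is polar and silicon-terminated: a free radical or cation at C3, next to the four-membered ring, would open or expand it. The C10 ester becomes the methyl group by hydride displacement for the same reason.
5. C9 is set by reagent-controlled reduction, C7/C8 by osmylation anti to C9–O and cyclic-sulfate inversion at C8 with (R)-2-methylbutanoate; angeloylation of C7–OH and desilylation finish.

Key step: step 6

Remark (locants): atoms are numbered as in the target throughout (C1 ketone, C2=C3(Me), cyclobutane C4–C5–C11–C10 with Me on C10, C6 CMe2, C7–C9 carbinols). "Upper face" is the cyclobutane face that carries C1 and C3 in the target; "lower face" carries C6 and C9.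

Remark (assumption): in step 4 the ligand enantiomer that gives the (3R,4R) adduct is used; in step 9 the oxazaborolidine is assumed to treat the fully substituted C10 as the large group.

Remark (assumption): 9, 33 and 37 are taken as commercially available.

## Route

Step 1
Reactants: 1 methyl 3,3-dimethylpent-4-enoate
Product: 2 3,3-dimethylpent-4-enal
Conditions: DIBAL-H (1.05 equiv), CH2Cl2, −78 °C; Rochelle salt
Reagents that add atoms: none
Why: DIBAL-H ester-to-aldehyde reduction, which should stop at the aldehyde because the aluminium hemiacetal is stable at −78 °C; no stereocentre is formed.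

Step 2
Reactants: 2 3,3-dimethylpent-4-enal
Product: 3 (E)-triethyl[(3,3-dimethylpenta-1,4-dien-1-yl)oxy]silane
Conditions: TESOTf, Et3N, CH2Cl2, 0 °C → rt
Reagents that add atoms: triethylsilyl triflate, CC[Si](CC)(CC)OS(=O)(=O)C(F)(F)F
Why: Soft enolisation and O-silylation of the only enolisable position should give the enol silane, E being expected because the tert-alkyl group avoids the silyloxy group; TES is chosen so that C11–O can later be freed with mild acid beside an allylsilane and a TBS ether.

Step 3
Reactants: 4 propiolic acid; 5 3,5-dimethyl-1H-pyrazole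
Product: 6 1-(3,5-dimethyl-1H-pyrazol-1-yl)prop-2-yn-1-one
Conditions: DCC, CH2Cl2, 0 °C
Reagents that add atoms: 3,5-dimethyl-1H-pyrazole (5), Cc1cc(C)[nH]n1
Why: Carbodiimide N-acylation gives the two-point-binding propiolamide that a chiral Lewis acid can chelate; no stereocentre is formed.

Step 4
Reactants: 3 (E)-enol silane; 6 N-propioloylpyrazole
Product: 7 (3R,4R)-cyclobutenoyl pyrazole (C5 side chain and C11–OTES trans)
Conditions: Cu(NTf2)2 (10 mol %), chiral 3-(2-naphthyl)alanine amide ligand (11 mol %), MeCN, 4 Å MS, −40 °C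
Reagents that add atoms: 1-(3,5-dimethyl-1H-pyrazol-1-yl)prop-2-yn-1-one (6), C#CC(=O)n1nc(C)cc1C
Why: Catalytic enantioselective stepwise [2+2] cycloaddition (Mukaiyama–Michael addition to the chelated propiolamide, then closure of the allenolate onto the silyloxocarbenium ion), in which the chiral Cu(II) complex selects the enol-silane face that becomes C5 and ring closure places the C11 silyloxy group trans to the tert-alkyl group.

Step 5
Reactants: 7 (3R,4R)-cyclobutenoyl pyrazole
Product: 8 methyl (3R,4R)-3-(2-methylbut-3-en-2-yl)-4-(triethylsilyloxy)cyclobut-1-ene-1-carboxylate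
Conditions: MeOH, DMAP (0.2 equiv), CH2Cl2, 0 °C → rt
Reagents that add atoms: methanol, CO
Why: N-Acylpyrazoles are activated amides and should undergo DMAP-catalysed acyl transfer to methanol without touching the strained enoate or the two stereocentres.

Step 6
Reactants: 8 cyclobutene ester; 9 (2-bromoallyl)trimethylsilane; 10 acrolein
Product: 14 methyl (1R,2R,3R,4S)-cyclobutane-1-carboxylate with quaternary C10 (CO2Me and 1-hydroxyprop-2-en-1-yl), C11 OTES, C5 2-methylbut-3-en-2-yl and C4 3-(trimethylsilyl)prop-1-en-2-yl (both C9 epimers), via Grignard reagent 11 (not isolated), via magnesium cuprate 12 (not isolated), via magnesium enolate 13 (not isolated)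
Conditions: 9, Mg, THF, 50 °C; CuBr·SMe2 (0.5 equiv per Grignard), THF, −78 °C; add 8, −78 → −50 °C; acrolein (3 equiv), −78 °C; sat. aq. NH4Cl at −78 °C
Reagents that add atoms: (2-bromoallyl)trimethylsilane (9, as its Grignard reagent), C=C(Br)C[Si](C)(C)C; acrolein (10), C=CC=O
Why: The diorganocuprate adds to the strained enoate at the β-carbon C4 (π-complex, Cu(III) β-adduct, reductive elimination) and leaves the magnesium enolate of C10, which adds to the carbonyl group of acrolein through a closed six-membered transition state; the closest known reaction type is the three-component conjugate addition–aldol coupling of organocopper reagents with enones and enoates. No ring is closed: the two skeletal bonds C3–C4 and C9–C10 are formed across the former C4=C10 bond. C4 is set by approach of the cuprate anti to the tert-alkyl group on the neighbouring C5. C10 is set because the aldehyde must approach anti to both cis neighbours, the new C4 side chain and the C11 silyl ether, which puts C9 on the lower face (1,3-cis to the C6 chain) and the ester on the upper face; the C9 carbinol is not controlled and is corrected in steps 8 and 9. The step needs 1,4- over 1,2-addition, which the soft cuprate and the strain released at C4=C10 should secure, and it needs the β-silyloxy enolate to survive, which −78 °C, the magnesium counter-ion, the poor overlap of the C11–O bond with the enolate π-system in the four-membered ring and a cold quench (also against retro-aldol cleavage) should secure.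

Step 7
Reactants: 14 cyclobutane triene
Product: 15 bicyclo[4.1.1]octene allylic alcohol (C7=C8; C9 epimers)
Conditions: Grubbs second-generation catalyst (10 mol %), 1,4-benzoquinone (20 mol %), toluene (2 mM), 80 °C
Reagents that add atoms: none
Why: Ring-closing metathesis of the C6 and C9 vinyl groups, which step 6 placed cis-1,3 on the lower face, should close the seven-membered ring with loss of ethene, since any other alkene pair would give a trans-fused bicyclo[3.2.0] ring.

Step 8
Reactants: 15 bicyclic allylic alcohol
Product: 16 bicyclic enone (C9 ketone, C10 ester)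
Conditions: Dess–Martin periodinane, NaHCO3, CH2Cl2, 0 °C → rt
Reagents that add atoms: none
Why: Dess–Martin oxidation converges both C9 epimers on one enone, whose β-keto ester has a quaternary α-carbon and cannot enolise.

Step 9
Reactants: 16 bicyclic enone
Product: 17 (9R)-allylic alcohol
Conditions: (S)-Me-CBS (1.0 equiv), catecholborane (2 equiv), toluene, −78 °C
Reagents that add atoms: none
Why: Corey–Bakshi–Shibata reduction is used because the substrate itself offers almost no facial bias at C9 (C4 and C11 flank the lower bridge alike), so the oxazaborolidine, binding the ketone anti to the fully substituted C10, is relied on to deliver hydride 1,2 to the s-trans enone and give the 9R carbinol.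

Step 10
Reactants: 17 (9R)-allylic alcohol
Product: 18 C9 TBS ether
Conditions: TBSOTf, 2,6-lutidine, CH2Cl2, −78 → 0 °C
Reagents that add atoms: tert-butyldimethylsilyl triflate, CC(C)(C)[Si](C)(C)OS(=O)(=O)C(F)(F)F
Why: Silyl ether formation under non-basic conditions avoids retro-aldol cleavage of the β-hydroxy ester and masks C9–OH until the last step.

Step 11
Reactants: 18 C9 TBS ether
Product: 19 C10 hydroxymethyl compound
Conditions: DIBAL-H (3 equiv), CH2Cl2, −78 → −20 °C; Rochelle salt
Reagents that add atoms: none
Why: DIBAL-H reduction of the hindered ester to the primary alcohol, kept cold to limit 1,5-silyl migration from O9 or O11.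

Step 12
Reactants: 19 C10 hydroxymethyl compound
Product: 20 C10 mesyloxymethyl compound
Conditions: MsCl, Et3N, CH2Cl2, 0 °C
Reagents that add atoms: methanesulfonyl chloride, CS(=O)(=O)Cl
Why: Sulfonylation of the neopentyl-type primary alcohol through the sulfene proceeds at oxygen and is insensitive to the hindrance at carbon.

Step 13
Reactants: 20 C10 mesyloxymethyl compound
Product: 21 C10 methyl compound
Conditions: LiEt3BH (6 equiv), THF, 0 → 65 °C
Reagents that add atoms: none
Why: SN2 hydride displacement of the mesylate (Super-Hydride reduction) is chosen over radical deoxygenation, which would open the ring through the cyclobutylcarbinyl radical; in the bicycle the CH2OMs group is equatorial and two of its β-carbons are tied back in the four-membered ring.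

Step 14
Reactants: 21 C10 methyl compound
Product: 22 C11 cyclobutanol
Conditions: PPTS (0.3 equiv), MeOH/CH2Cl2, rt
Reagents that add atoms: none
Why: Acid-catalysed methanolysis should remove the triethylsilyl ether selectively beside the bulkier TBS ether and the allylsilane.

Step 15
Reactants: 22 C11 cyclobutanol
Product: 23 C11 cyclobutanone
Conditions: Dess–Martin periodinane, NaHCO3, CH2Cl2, rt
Reagents that add atoms: none
Why: Dess–Martin oxidation gives the cyclobutanone, in which C10 is quaternary and C5 cannot epimerise because its other configuration is excluded by the lower bridge.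

Step 16
Reactants: 23 C11 cyclobutanone
Product: 26 C11 carbaldehyde (formyl group on the upper face), via enol ether 24 (not isolated), via C11-epimeric aldehyde 25 (not isolated)
Conditions: MeOCH2PPh3Cl, KHMDS, THF, 0 °C → rt; then 1 M aq. HCl, THF, rt
Reagents that add atoms: (methoxymethyl)triphenylphosphonium chloride, COC[P+](c1ccccc1)(c1ccccc1)c1ccccc1.[Cl-]; water, O
Why: Wittig methoxymethylenation and hydrolysis of the enol ether (one-carbon homologation) install C1, and C11 is set by equilibration through the enol, the formyl group being expected to prefer the upper position because the lower position at C11 lies over the C6–C9 bridge (C9–OTBS and a C6 methyl).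

Step 17
Reactants: 26 C11 carbaldehyde
Product: 27 tricyclic homoallylic alcohol (C1–OH, exocyclic C3 methylene; C1 epimers)
Conditions: BF3·OEt2 (1.5 equiv), CH2Cl2, −78 °C
Reagents that add atoms: none
Why: Intramolecular Hosomi–Sakurai allylation, in which the allylsilane terminus C2 attacks the activated aldehyde C1 (six-membered ring C1–C2–C3–C4–C10–C11, a bicyclo[3.1.1]heptane) and the β-silyl cation collapses at once to the exocyclic C3 methylene; the C1 carbinol configuration is irrelevant.

Step 18
Reactants: 27 tricyclic homoallylic alcohol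
Product: 29 tricyclic C2=C3 enone (9-OTBS, C7=C8), via β,γ-unsaturated ketone 28 (not isolated)
Conditions: Dess–Martin periodinane, NaHCO3, CH2Cl2, rt; then DBU (0.2 equiv), CH2Cl2, rt
Reagents that add atoms: none
Why: Dess–Martin oxidation followed by base-mediated migration of the exocyclic double bond into conjugation through the C2 dienolate gives the enone; C4 and C11 are bridgeheads and cannot enolise.

Step 19
Reactants: 29 tricyclic enone
Product: 30 7,8-diol (both hydroxyls anti to C9–OTBS)
Conditions: OsO4 (5 mol %), NMO, acetone/H2O (5:1), rt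
Reagents that add atoms: osmium tetroxide, O=[Os](=O)(=O)=O; N-methylmorpholine N-oxide, C[N+]1([O-])CCOCC1; water, O
Why: Catalytic OsO4/NMO syn-dihydroxylation should take the electron-rich cis C7=C8 bond in preference to the conjugated C2=C3 bond and from the face anti to the allylic C9–OTBS group, which sets C7 as in the target and C8 for later inversion.

Step 20
Reactants: 30 7,8-diol
Product: 32 7,8-cyclic sulfate, via cyclic sulfite 31 (not isolated)
Conditions: SOCl2, Et3N, CH2Cl2, 0 °C; then RuCl3·xH2O (1 mol %), NaIO4, MeCN/CCl4/H2O, 0 °C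
Reagents that add atoms: thionyl chloride, O=S(Cl)Cl; sodium periodate, [Na+].[O-]I(=O)(=O)=O
Why: Cyclic sulfate formation (cyclic sulfite, then fast Ru-catalysed S-oxidation) activates the diol as an epoxide equivalent without changing either carbinol centre.

Step 21
Reactants: 32 7,8-cyclic sulfate; 33 (R)-2-methylbutanoic acid
Product: 36 C7-hydroxy C8-(R)-2-methylbutanoate (9-OTBS), via caesium (R)-2-methylbutanoate 34 (not isolated), via sulfate monoester 35 (not isolated)
Conditions: 33 (3 equiv), Cs2CO3 (1.5 equiv), DMF, 40 °C; then conc. H2SO4 (cat.), H2O (1 equiv), THF, rt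
Reagents that add atoms: (R)-2-methylbutanoic acid (33), CC[C@@H](C)C(=O)O
Why: SN2 opening of the cyclic sulfate by the carboxylate should occur at C8 with inversion, because C7 is neopentyl to C6; acid hydrolysis of the sulfate monoester with S–O cleavage then frees C7–OH with retention, so the ester sits at C8 cis to C9–O and C7–OH is the only free hydroxyl.

Step 22
Reactants: 36 C7-hydroxy C8-ester; 37 angelic acid
Product: 39 9-O-TBS ether of the target, via mixed anhydride 38 (not isolated)
Conditions: 37, 2,4,6-trichlorobenzoyl chloride, Et3N, toluene, rt; then 36, 80 °C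
Reagents that add atoms: angelic acid (37), C/C=C(/C)C(=O)O
Why: Yamaguchi-type acylation through the mixed anhydride, run without DMAP or alkoxide, is used to keep the Z geometry of the angelate and to avoid acyl migration from O8.

Step 23
Reactants: 39 9-O-TBS ether of the target
Product: 40 CNP0206166.1
Conditions: HF·pyridine, pyridine, THF, 0 °C → rt
Reagents that add atoms: none
Why: Fluoride-mediated desilylation under buffered, weakly acidic conditions should free the hindered C9–OH without ester migration or angelate isomerisation.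

## Compound list

1 | methyl 3,3-dimethylpent-4-enoate | C=CC(C)(C)CC(=O)OC | starting material
2 | 3,3-dimethylpent-4-enal | C=CC(C)(C)CC=O | intermediate
3 | (E)-triethyl[(3,3-dimethylpenta-1,4-dien-1-yl)oxy]silane | CC[Si](CC)(CC)O/C=C/C(C)(C)C=C | intermediate
4 | propiolic acid | C#CC(=O)O | starting material
5 | 3,5-dimethyl-1H-pyrazole | Cc1cc(C)[nH]n1 | starting material
6 | 1-(3,5-dimethyl-1H-pyrazol-1-yl)prop-2-yn-1-one | C#CC(=O)n1nc(C)cc1C | intermediate
7 | (3,5-dimethyl-1H-pyrazol-1-yl)[(3R,4R)-3-(2-methylbut-3-en-2-yl)-4-(triethylsilyloxy)cyclobut-1-en-1-yl]methanone | Cc1cc(C)n(n1)C(=O)C2=C[C@H](C(C)(C)C=C)[C@H]2O[Si](CC)(CC)CC | intermediate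
8 | methyl (3R,4R)-3-(2-methylbut-3-en-2-yl)-4-(triethylsilyloxy)cyclobut-1-ene-1-carboxylate (C10=C4 cyclobutene; C5 side chain and C11–OTES trans) | COC(=O)C1=C[C@H](C(C)(C)C=C)[C@H]1O[Si](CC)(CC)CC | intermediate
9 | (2-bromoallyl)trimethylsilane | C=C(Br)C[Si](C)(C)C | starting material
10 | acrolein | C=CC=O | starting material
11 | [3-(trimethylsilyl)prop-1-en-2-yl]magnesium bromide | C=C([Mg]Br)C[Si](C)(C)C | intermediate
12 | bromomagnesium bis[3-(trimethylsilyl)prop-1-en-2-yl]cuprate | C=C(C[Si](C)(C)C)[Cu-]C(=C)C[Si](C)(C)C.[Mg+]Br | intermediate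
13 | bromomagnesium ester enolate of the C4 adduct (C10=C(OMe)OMgBr) | COC(O[Mg]Br)=C1[C@H](O[Si](CC)(CC)CC)[C@@H](C(C)(C)C=C)[C@@H]1C(=C)C[Si](C)(C)C | intermediate
14 | methyl (1R,2R,3R,4S)-1-(1-hydroxyprop-2-en-1-yl)-3-(2-methylbut-3-en-2-yl)-2-(triethylsilyloxy)-4-[3-(trimethylsilyl)prop-1-en-2-yl]cyclobutane-1-carboxylate, both carbinol (C9) epimers | C=CC(O)[C@@]1(C(=O)OC)[C@H](O[Si](CC)(CC)CC)[C@H]([C@@H]1C(=C)C[Si](C)(C)C)C(C)(C)C=C | intermediate
15 | bicyclo[4.1.1]octene (bridgeheads C5, C10; bridge C6(Me2)–C7=C8–C9) with C9–OH (both epimers), C10 CO2Me, C11 OTES and C4 silylallyl group on the upper face | C1=CC(O)[C@@]2(C(=O)OC)[C@H](O[Si](CC)(CC)CC)[C@H]([C@@H]2C(=C)C[Si](C)(C)C)C1(C)C | intermediate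
16 | C9 ketone of 15 (C7=C8–C9=O enone, C10 CO2Me) | C1=CC(=O)[C@@]2(C(=O)OC)[C@H](O[Si](CC)(CC)CC)[C@H]([C@@H]2C(=C)C[Si](C)(C)C)C1(C)C | intermediate
17 | (9R)-allylic alcohol of the bicycle (C10 CO2Me, C11 OTES) | C1=C[C@@H](O)[C@@]2(C(=O)OC)[C@H](O[Si](CC)(CC)CC)[C@H]([C@@H]2C(=C)C[Si](C)(C)C)C1(C)C | intermediate
18 | (9R)-9-O-TBS ether of 17 | C1=C[C@@H](O[Si](C)(C)C(C)(C)C)[C@@]2(C(=O)OC)[C@H](O[Si](CC)(CC)CC)[C@H]([C@@H]2C(=C)C[Si](C)(C)C)C1(C)C | intermediate
19 | C10 hydroxymethyl bicycle (9-OTBS, 11-OTES) | C1=C[C@@H](O[Si](C)(C)C(C)(C)C)[C@@]2(CO)[C@H](O[Si](CC)(CC)CC)[C@H]([C@@H]2C(=C)C[Si](C)(C)C)C1(C)C | intermediate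
20 | C10 mesyloxymethyl bicycle | C1=C[C@@H](O[Si](C)(C)C(C)(C)C)[C@@]2(COS(C)(=O)=O)[C@H](O[Si](CC)(CC)CC)[C@H]([C@@H]2C(=C)C[Si](C)(C)C)C1(C)C | intermediate
21 | C10 methyl bicycle (9-OTBS, 11-OTES) | C1=C[C@@H](O[Si](C)(C)C(C)(C)C)[C@@]2(C)[C@H](O[Si](CC)(CC)CC)[C@H]([C@@H]2C(=C)C[Si](C)(C)C)C1(C)C | intermediate
22 | C11 cyclobutanol (OH on the upper face; 9-OTBS) | C1=C[C@@H](O[Si](C)(C)C(C)(C)C)[C@@]2(C)[C@H](O)[C@H]([C@@H]2C(=C)C[Si](C)(C)C)C1(C)C | intermediate
23 | C11 cyclobutanone (9-OTBS) | C1=C[C@@H](O[Si](C)(C)C(C)(C)C)[C@@]2(C)C(=O)[C@H]([C@@H]2C(=C)C[Si](C)(C)C)C1(C)C | intermediate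
24 | C11 methoxymethylidene enol ether (E/Z) | C1=C[C@@H](O[Si](C)(C)C(C)(C)C)[C@@]2(C)C(=COC)[C@H]([C@@H]2C(=C)C[Si](C)(C)C)C1(C)C | intermediate
25 | C11 carbaldehyde, formyl on the lower face (11S) | C1=C[C@@H](O[Si](C)(C)C(C)(C)C)[C@@]2(C)[C@@H](C=O)[C@H]([C@@H]2C(=C)C[Si](C)(C)C)C1(C)C | intermediate
26 | C11 carbaldehyde, formyl on the upper face (11R), cis-1,3 to the C4 silylallyl group | C1=C[C@@H](O[Si](C)(C)C(C)(C)C)[C@@]2(C)[C@H](C=O)[C@H]([C@@H]2C(=C)C[Si](C)(C)C)C1(C)C | intermediate
27 | tricyclic (longipinane skeleton) C1 alcohol with exocyclic C3 methylene, C7=C8 and 9-OTBS (C1 epimers) | C1=C[C@@H](O[Si](C)(C)C(C)(C)C)[C@@]2(C)[C@@H]3C(O)CC(=C)[C@H]2[C@@H]3C1(C)C | intermediate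
28 | tricyclic C1 ketone with exocyclic C3 methylene (β,γ-unsaturated) | C1=C[C@@H](O[Si](C)(C)C(C)(C)C)[C@@]2(C)[C@@H]3C(=O)CC(=C)[C@H]2[C@@H]3C1(C)C | intermediate
29 | (9R)-9-(tert-butyldimethylsilyloxy)longipina-2,7-dien-1-one (target locants) | C1=C[C@@H](O[Si](C)(C)C(C)(C)C)[C@@]2(C)[C@@H]3C(=O)C=C(C)[C@H]2[C@@H]3C1(C)C | intermediate
30 | 7,8-diol of 29: 7-OH and 8-OH cis to each other and trans to 9-OTBS (7S; C8 epimeric to the target) | O[C@@H]1[C@H](O)[C@@H](O[Si](C)(C)C(C)(C)C)[C@@]2(C)[C@@H]3C(=O)C=C(C)[C@H]2[C@@H]3C1(C)C | intermediate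
31 | 7,8-cyclic sulfite of 30 | O1[C@@H]2[C@H](OS1=O)[C@@H](O[Si](C)(C)C(C)(C)C)[C@@]3(C)[C@@H]4C(=O)C=C(C)[C@H]3[C@@H]4C2(C)C | intermediate
32 | 7,8-cyclic sulfate of 30 | O1[C@@H]2[C@H](OS1(=O)=O)[C@@H](O[Si](C)(C)C(C)(C)C)[C@@]3(C)[C@@H]4C(=O)C=C(C)[C@H]3[C@@H]4C2(C)C | intermediate
33 | (R)-2-methylbutanoic acid | CC[C@@H](C)C(=O)O | starting material
34 | caesium (R)-2-methylbutanoate | CC[C@@H](C)C(=O)[O-].[Cs+] | intermediate
35 | caesium 7-O-sulfate of the C8 (R)-2-methylbutanoate (8-O cis to 9-OTBS, 7-O trans) | [O-]S(=O)(=O)O[C@@H]1[C@@H](OC(=O)[C@H](C)CC)[C@@H](O[Si](C)(C)C(C)(C)C)[C@@]2(C)[C@@H]3C(=O)C=C(C)[C@H]2[C@@H]3C1(C)C.[Cs+] | intermediate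
36 | 7-hydroxy-8-[(2R)-2-methylbutanoyloxy]-9-(tert-butyldimethylsilyloxy)longipin-2-en-1-one (target configuration at C7, C8, C9) | O[C@@H]1[C@@H](OC(=O)[C@H](C)CC)[C@@H](O[Si](C)(C)C(C)(C)C)[C@@]2(C)[C@@H]3C(=O)C=C(C)[C@H]2[C@@H]3C1(C)C | intermediate
37 | angelic acid, (Z)-2-methylbut-2-enoic acid | C/C=C(/C)C(=O)O | starting material
38 | angelic 2,4,6-trichlorobenzoic anhydride | C/C=C(/C)C(=O)OC(=O)c1c(Cl)cc(Cl)cc1Cl | intermediate
39 | 9-O-TBS ether of the target | C/C=C(/C)C(=O)O[C@@H]1[C@@H](OC(=O)[C@H](C)CC)[C@@H](O[Si](C)(C)C(C)(C)C)[C@@]2(C)[C@@H]3C(=O)C=C(C)[C@H]2[C@@H]3C1(C)C | intermediate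
40 | CNP0206166.1: (4R,5S,7S,8S,9S,10R,11R)-7-angeloyloxy-9-hydroxy-8-[(2R)-2-methylbutanoyloxy]longipin-2-en-1-one (target locants) | C/C=C(/C)C(=O)O[C@@H]1[C@@H](OC(=O)[C@H](C)CC)[C@@H](O)[C@@]2(C)[C@@H]3C(=O)C=C(C)[C@H]2[C@@H]3C1(C)C | target

## Step count and risks

Total step count: 23. Longest linear sequence: 22 steps (1 → 40 through steps 1, 2 and 4–23; step 3 is a one-step branch).

Steps most likely to fail:

Step 6. The magnesium enolate may be lost before it meets acrolein, by β-elimination of the C11 silyloxide or proton transfer; acrolein may be consumed by the organocopper residue; or the hindered aldolate may revert on warming. The fallback separates the two bond formations. It sets out from 8: copper-catalysed conjugate addition of 11 in the presence of chlorotrimethylsilane should give the trimethylsilyl ketene acetal F1, which is freed from copper salts. A Mukaiyama aldol addition of F1 to acrolein (BF3·OEt2, CH2Cl2, −78 °C) should then take place on the same face, the ketene acetal being far more nucleophilic than the allylsilane. This returns to the route at 14.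

Step 7. Closure may be slower than ruthenium hydride isomerisation of the allylic carbinol or intermolecular metathesis at the C9 vinyl group. The catalyst must finish on a neopentyl vinyl group, and the ring pucker that brings C6 and C9 together also presses the upper C4 and C11 substituents against each other. The fallback reverses the order of oxidation and ring closure. It sets out from 14: Dess–Martin oxidation gives the dienone F2. Its metathesis (Hoveyda–Grubbs II, Ti(OiPr)4, toluene, 80 °C) must start at the C6 vinyl group and end on the acryloyl unit, which neither isomerises nor homodimerises readily, and C9 is already planar. This returns to the route at 16.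

Step 17 (with the C11 setting of step 16). The formyl group may settle on the lower face of C11, out of reach of the allylsilane, or the Lewis acid may cause protodesilylation before the strained ring closes. The fallback makes the closure stereoconvergent at C11. It sets out from 23: Peterson olefination with 2-lithio-2-(trimethylsilyl)-1,3-dithiane gives the ketene dithioacetal F3. Trifluoroacetic acid (CH2Cl2, −20 → 0 °C) protonates C11 reversibly, so both C11 configurations interconvert through F3 while only the dithienium ion on the upper face is captured by the allylsilane, giving the spiro-dithiane F4. Oxidative dethioketalisation (PhI(OCOCF3)2, aq. MeCN) gives 28, which is isomerised with DBU as in step 18. This returns to the route at 29.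

## Further compounds

F1 | step 6 | methyl trimethylsilyl ketene acetal of the C4 conjugate adduct | COC(O[Si](C)(C)C)=C1[C@H](O[Si](CC)(CC)CC)[C@@H](C(C)(C)C=C)[C@@H]1C(=C)C[Si](C)(C)C
F2 | step 7 | C9 ketone of 14 (acyclic dienone, vinyl ketone on C10) | C=CC(=O)[C@@]1(C(=O)OC)[C@H](O[Si](CC)(CC)CC)[C@H]([C@@H]1C(=C)C[Si](C)(C)C)C(C)(C)C=C
F3 | step 17 | C11 ketene dithioacetal (2-ylidene-1,3-dithiane) of 23 | C1=C[C@@H](O[Si](C)(C)C(C)(C)C)[C@@]2(C)C(=C3SCCCS3)[C@H]([C@@H]2C(=C)C[Si](C)(C)C)C1(C)C
F4 | step 17 | tricyclic C1 spiro-1,3-dithiane with exocyclic C3 methylene | C1=C[C@@H](O[Si](C)(C)C(C)(C)C)[C@@]2(C)[C@@H]3C4(SCCCS4)CC(=C)[C@H]2[C@@H]3C1(C)C
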